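All constants were set for the occasion.

If you want to know what this flask ends with, ask how much target the starting material still meets on its way.

starting material 0.80 M (fed, over 20 h); capture agent 0.0800 M; time 15 d; the fed solution adds 1.0 times the starting volume

    starting material + target → side product (k1 = 0.046 L mol⁻¹ h⁻¹)
    open intermediate → target (k2 = 0.069 h⁻¹)
    starting material → open intermediate (k3 = 0.087 h⁻¹)
    open intermediate + capture agent → trapped intermediate (k4 = 0.11 L mol⁻¹ h⁻¹)

- the state of affairs at 15 d: stopped, and by what, or still going (forward and back rates have come level / it is still moving / all of the starting material has reacted)
- part of the starting material gone at 15 d
- the target standing at 15 d, as a percentage of the starting material charged
- the side product standing at 15 d, as a percentage of the starting material charged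
- amount of target if the flask were left three thousand times as long, in percent of the starting material charged

- percentages count the starting material that a species holds: one side product counts as two
- every charge counts on the volume at the start, and the solution that is fed holds the whole dose
- the reaction counts as stopped when no species that holds the starting material changes by six tenths of a point or more over the second half of the time
- run time (flask): 15 d

Take the ladder of times from the fastest rung. Starting material opens with a half-life of 0.33 d, open intermediate closes to target with 0.42 d, the feed lasts 20 h, capture of open intermediate at the charged capture agent takes 3.3 d, and the run lasts 15 d. Both first half-lives are far shorter than the run, so you should expect a flask in which the starting material has reacted well before the end. Capture is slower than closing, so treat it as a small correction; I reckon the side step as a second correction.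

To reckon it, note that an average portion of starting material enters in mid-feed and lives about 11.5 h more, so it reacts near 21.5 h, close to the end of the feed at 20 h. My plain balances for that moment, corrections dropped, leave 47.4 % as starting material and 33.1 % as open intermediate. That makes 19.5 % target, and in the full volume c(target) is 0.0780 M. Now call the leak the side step's rate constant times that c(target), divided by the opening step's rate constant, and counted two-fold, as one side product holds two: the points of side product gained per point of starting material that reacts. My reckoning puts it at 8.25 %.

The forecast says all of the starting material has reacted, with 100 % gone, target 85.5 %, side product 10 %, and target 85.5 % after the long wait, on the ground that “everything has drained well before” the end. Its side product stands above my leak.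

The simulation gives all of the starting material has reacted, with 100 % gone, target 86.6 %, side product 8.88 %, and target 86.6 % after the long wait, so the forecast stands within its margins on every count, and ten times as long leaves the target of this flask where it was. At the end of the feed, 0.833 d, this flask held 46.7 % starting material beside 18.1 % target, so the side step still had both partners. By 3.00 d side product stood at 8.79 %. At half of the time, 7.50 d, this flask held 8.88 % side product. The leak falls 0.63 percentage points short of the flask. Scaled in proportion to the charge, for the neighbour flask with 2.0 M of starting material, it gives 20.6 %, and that flask stands at 18.2 % side product.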